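Whatever reagent is left over in west, south and south-west equals the two substrates left over together, as a fraction u of each charge: at 2.00 equiv on the left-handed substrate, reagent matches the two substrates together, and each step spends one reagent and one substrate.

| setting | winter | spring | autumn | west | south | south-west |
|---|---|---|---|---|---|---|
| left-handed substrate | 0.50 M | 0.50 M | 0.50 M | 0.50 M | 0.50 M | 0.50 M |
| right-handed substrate | 0.50 M | 0.50 M | 0.50 M | 0.50 M | 0.50 M | 0.50 M |
| reagent | 2 equiv | 2 equiv | 2 equiv | 2.00 equiv | 2.00 equiv | 2.00 equiv |
| free catalyst | 0.1 mol% | 0.1 mol% | 0.1 mol% | 0.1 mol% | 0.1 mol% | 0.1 mol% |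
| racemization catalyst | 0.2 mol% | 0.2 mol% | 0.2 mol% | 0.2 mol% | 0.2 mol% | 0.2 mol% |
| added ligand | 1.1 mM | 1.1 mM | 1.7 mM | 1.1 mM | 1.1 mM | 1.1 mM |
| impurity | 0.15 mM | 0.35 mM | 0.23 mM | 0.23 mM | 0.23 mM | 0.23 mM |
| temperature | −10 °C | 23 °C | −10 °C | 5 °C | 35 °C | −25 °C |
| remark | run made earlier | run made earlier | run made earlier |  |  |  |
| time |  |  |  | 2.0 h | 2.0 h | 2.0 h |

winter run (percent of the left-handed substrate and right-handed substrate together charged)

| time / h | left-handed product / % |
|---|---|
| 1.33 | 43 |
| 3.00 | 49 |
| 4.00 | 53 |
| 5.00 | 53 |

spring run (percent of the left-handed substrate and right-handed substrate together charged)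

| time / min | left-handed product / % |
|---|---|
| 15.0 | 49 |
| 30.0 | 60 |
| 50.0 | 60 |
| 60.0 | 66 |

autumn run (percent of the left-handed substrate and right-handed substrate together charged)

| time / h | left-handed product / % |
|---|---|
| 0.667 | 30 |
| 2.00 | 45 |
| 3.00 | 42 |
| 5.00 | 47 |

(each reading ± 1.5 percentage points)

- free catalyst is single-handed; left-handed substrate and right-handed substrate are mirror images of each other, charged as a racemate, each of them at the stated concentration
- the analysis behind the earlier runs scatters by 1.5 percentage points, standard deviation
- what may be going on: reagent + free catalyst + left-handed substrate -> free catalyst + left-handed product; reagent + free catalyst + right-handed substrate -> free catalyst + right-handed product; left-handed substrate + racemization catalyst <-> right-handed substrate + racemization catalyst; free catalyst + added ligand <-> idle complex; racemization catalyst + impurity -> spent catalyst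

- which flask leads in amount of left-handed product, in percent of the left-handed substrate and right-handed substrate together charged ("all alike" within 1.5 percentage points) (west / south / south-west / all alike)
- how much left-handed product is there at the end, in percent of the left-handed substrate and right-handed substrate together charged: west
- how much left-handed product is there at the end, in percent of the left-handed substrate and right-handed substrate together charged: south
- how much left-handed product is there at the end, in percent of the left-handed substrate and right-handed substrate together charged: south-west

With the catalyst taken as steady, the loss of u goes as u squared, so u = 1/(1+κt), with κ a clock per hour. Left-handed product P, as a fraction of the two substrates charged, is then f(1−u), so t/P runs straight in t with slope 1/f.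

In the spring run the later readings average 62.0% at 46.7 min. Together with the first reading, 49% at 15.0 min, they give the left-handed share f, the mean fraction of the two products together that is left-handed: 0.709. The clock there reads 8.95 h⁻¹.

The same share puts the winter clock at 1.16 h⁻¹ from its first reading. Taking ln κ as straight in temperature between winter and spring gives west 2.93 h⁻¹, south 18.8 h⁻¹ and south-west 0.457 h⁻¹. At 2.0 h this reckoning stands at 60.6%, 69.1% and 33.9%, so south leads.

The weak link is the winter clock: its second reading gives 0.745 h⁻¹. The mean of the two, 0.952 h⁻¹, brings south-west down to 28.9%, so that flask is held between the two values.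

The forecast also names south, with west 57% (50% to 64%), south 75% (65% to 86%) and south-west 37% (29% to 44%). Of south it says “racemization is fast, limited by selectivity”. It stands above this reckoning there.

The flasks give west 57.8%, south 68.5% and south-west 32.8%, and south leads.

    reagent + free catalyst + left-handed substrate → free catalyst + left-handed product (k = 280 M⁻² min⁻¹, Ea = 43.0 kJ mol⁻¹)
    reagent + free catalyst + right-handed substrate → free catalyst + right-handed product (k = 110 M⁻² min⁻¹, Ea = 42.0 kJ mol⁻¹)
    left-handed substrate + racemization catalyst ⇌ right-handed substrate + racemization catalyst, rate k3*[racemization catalyst]*[left-handed substrate] forward; the back reaction follows from the equilibrium constant (k = 98.0 M⁻¹ min⁻¹, Ea = 47.0 kJ mol⁻¹)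
    free catalyst + added ligand ⇌ idle complex (K = 2000 M⁻¹, k = 45.0 M⁻¹ min⁻¹, Ea = 47.0 kJ mol⁻¹, ΔH = −58.0 kJ mol⁻¹)
    racemization catalyst + impurity → spent catalyst (k = 1200 M⁻¹ min⁻¹, Ea = 43.0 kJ mol⁻¹)
    (constants at 5 °C)

South has converted 98.4% of the two substrates, and the share read off spring turns that into 69.8%; south holds 68.5%. South stands 36 percentage points above south-west, and the largest single effect on that gap is what temperature does to the path to left-handed product: without it the gap is −28 points. A neighbour of west, charged with 0.500 equiv of reagent, keeps 1.4% of it, so reagent is the limiting reagent there. Its charge is a quarter of the two substrates, and the share makes that 17.5%; the neighbour holds 17.5%.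

The readings stem from a simulated flask for substances that don't exist.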